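A bench chemist who charges a ligand short counts each ligand as one exchange. We test that rule here.

| flask | starting complex | incoming ligand | leaving ligand | remark | time |
|---|---|---|---|---|---|
| south-west | 20 mM | 3 equiv | 3.4 equiv | run made earlier |  |
| east | 40 mM | 3 equiv | 5 equiv | run made earlier |  |
| delta | 20 mM | 3.00 equiv | 5.00 equiv |  | 40 min |
| epsilon | 20 mM | 1.00 equiv | 5.00 equiv |  | 40 min |
| eta | 20 mM | 0.500 equiv | 5.00 equiv |  | 40 min |

| run | time / min | complex with one exchanged / % | complex with two exchanged / % |
|---|---|---|---|
| south-west | 1.00 | 24.5 | 29.8 |
| south-west | 1.50 | 25.2 | 37.4 |
| south-west | 2.50 | 24.3 | 49.3 |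
| south-west | 4.00 | 24.4 | 52.9 |
| south-west | 6.00 | 25.7 | 55.4 |
| south-west | 10.0 | 24.4 | 49.7 |
| south-west | 15.0 | 21.9 | 45.8 |
| east | 1.00 | 25.7 | 42.5 |
| east | 1.50 | 29.6 | 49.9 |
| east | 2.50 | 31.4 | 53.8 |
| east | 4.00 | 32.0 | 52.4 |
| east | 6.00 | 28.3 | 51.8 |
| east | 10.0 | 28.5 | 46.1 |
| east | 15.0 | 24.3 | 42.3 |

(each reading ± 1 percentage point)

- a species is counted by the starting complex in it: one self-condensation product counts as two
- on the list of suspects stand: starting complex + incoming ligand <-> leaving ligand + complex with one exchanged; complex with one exchanged + incoming ligand <-> leaving ligand + complex with two exchanged; 2 starting complex -> self-condensation product; complex with two exchanged <-> isomer of the product; leaving ligand + starting complex -> side product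

- which of these holds the largest part of the starting complex at the end of delta (starting complex / complex with one exchanged / complex with two exchanged)
- which of these holds the largest part of the starting complex at the end of epsilon (starting complex / complex with one exchanged / complex with two exchanged)
- which of these holds the largest part of the starting complex at the end of eta (starting complex / complex with one exchanged / complex with two exchanged)
- how much complex with one exchanged is there at the end of eta, in percent of the starting complex charged

Eta charges less incoming ligand than starting complex, so that ligand is the limiting reagent of the exchange. Each exchange binds one incoming ligand and frees one leaving ligand. For eta we reckon: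

C = 0.500 equiv / 1.00 equiv = 50.0%

This C is the ligand ceiling: the share of the starting complex that could carry one exchange if every ligand bound once. Let A be complex with one exchanged, B complex with two exchanged, I the isomer and F free incoming ligand, all in percent of the complex charged. The ledger is then:

C = A + 2(B + I) + F

So A is C less the corrections.

The rule stops where B matches A. We read K, the equilibrium ratio of the second exchange, from the south-west readings at 4.00 min, ignoring the isomer, with L the leaving ligand. It is a reading and carries their scatter:

K = (B/A)(L/F) ≈ 6.00

B equals A at F/L = 0.167. Delta charges a ratio of 0.600, which is above that border. Eta charges 0.100, which is below it. Epsilon starts at 0.200, near the border. We therefore expect complex with two exchanged to lead in delta, and A to stay under C in eta. The runs do not show starting complex, so we leave open whether it leads in epsilon and eta.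

The forecast is firmer: complex with two exchanged for delta, starting complex for epsilon, starting complex for eta, and 17% of complex with one exchanged at the end of eta. Its ground: “the exchanges are fast”.

The flask gives complex with two exchanged for delta, complex with one exchanged for epsilon, complex with one exchanged for eta, and 32.8% of complex with one exchanged at the end of eta.

    starting complex + incoming ligand ⇌ leaving ligand + complex with one exchanged (K = 150, k = 15.0 M⁻¹ min⁻¹)
    complex with one exchanged + incoming ligand ⇌ leaving ligand + complex with two exchanged (K = 7.90, k = 34.0 M⁻¹ min⁻¹)
    2 starting complex → self-condensation product (k = 1.70 M⁻¹ min⁻¹)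
    complex with two exchanged ⇌ isomer of the product (K = 1.40, k = 0.0480 min⁻¹)
    leaving ligand + starting complex → side product (k = 0.0560 M⁻¹ min⁻¹)

Eta ends 17 percentage points under C. Of that gap, B and I take 11.6% of the complex charged as ligand, and free ligand is 5.65%. Eta's neighbour with 50 mM of starting complex keeps the equivalents, so C stays 50.0%. There A is 28.3%, B and I take 13.5%, and free ligand is 8.13%.

(The numbers in the tables are calculated on assumed constants, and the scatter is random.)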